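**Plan**
1. Retrosynthesis: the lactam N–C16 bond is cut first, giving the open-chain N-(pivaloyloxy)amide of (13E)-6β-acetoxy-9α-hydroxylabd-13-en-15-oic acid; C13=C14 is cut next (olefination) to a C13 methyl ketone whose rings A and B, C11–C13 and C16 come from (−)-sclareol.
2. Enabling feature: in the 13E enoyl unit the C16 methyl group is cis to the C15 acyl group across C13=C14, so its allylic C–H bonds sit in a fixed 1,5-relationship to the nitrogen on C15 and no other C–H bond can reach it; a nitrenoid on that nitrogen can only close the five-membered pyrrolinone ring.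
3. Forward order: side-chain degradation of sclareol; ring B re-oxidised (C8=C9 alkene → 8-en-7-one → 6,8-diene → 6α,9α-endoperoxide → 9α-hydroxy-7-en-6-one → 9α-hydroxy-6-ketone → 6β-acetate); chain extended by C14–C15; heterocycle closed in the last step by a haem nitrene transferase.
4. Stereochemistry: C5 and C10 from sclareol; C9 from α-face [4+2] addition of singlet oxygen anti to the C10 methyl; C8 from axial protonation in a dissolving-metal reduction; C6 from α-face hydride attack; the 13E geometry from the olefination.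

Key step: step 15

Remark: labdane numbering is used (lactam ring = C13=C14, C15=O, N, C16H2), "8βH" means the C17 methyl is α (equatorial), and the enzyme variant for step 15 is assumed to be obtainable by directed evolution on 20.

Step 1
Reactants: 1 (−)-sclareol
Product: 2 8α-hydroxy-14,15-dinorlabdan-13-one
Conditions: KMnO4, acetone/H2O, 0 °C
Reagents that add atoms: none
Why: Permanganate degradation of the vinyl carbinol (dihydroxylation of C14=C15, then glycol and α-hydroxy-carbonyl cleavage) stops at the C13 methyl ketone because C13 carries no hydrogen, and it leaves the ring stereocentres and the tertiary C8 alcohol untouched.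

Step 2
Reactants: 2 8α-hydroxy-14,15-dinorlabdan-13-one
Product: 3 14,15-dinorlabd-8-en-13-one
Conditions: HI (57% aq., substoichiometric), benzene, 80 °C
Reagents that add atoms: none
Why: Acid-mediated E1 dehydration of the tertiary C8 alcohol with alkene equilibration: every kinetic isomer re-ionises to the same C8 cation and the mixture should drain to the tetrasubstituted C8=C9 alkene, which erases C8 and C9 on purpose (both are rebuilt in steps 7 and 8).

Step 3
Reactants: 3 14,15-dinorlabd-8-en-13-one
Product: 4 13,13-(ethylenedioxy)-14,15-dinorlabd-8-ene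
Conditions: ethylene glycol, PPTS, benzene, reflux (Dean–Stark)
Reagents that add atoms: ethylene glycol, OCCO
Why: Acid-catalysed ketalisation with azeotropic water removal masks the C13 ketone for the base, oxidation and reduction steps that follow.

Step 4
Reactants: 4 13,13-(ethylenedioxy)-14,15-dinorlabd-8-ene
Product: 5 13,13-(ethylenedioxy)-14,15-dinorlabd-8-en-7-one
Conditions: CrO3, 3,5-dimethylpyrazole, CH2Cl2, −20 °C
Reagents that add atoms: chromium trioxide, O=[Cr](=O)=O
Why: Allylic C–H oxidation with the CrO3–3,5-dimethylpyrazole complex should attack the ring methylene C7, whose axial hydrogen overlaps with the C8=C9 π bond and is less shielded than the C11 methylene next to quaternary C10, giving the tetrasubstituted enone without a new stereocentre.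

Step 5
Reactants: 5 13,13-(ethylenedioxy)-14,15-dinorlabd-8-en-7-one
Product: 7 13,13-(ethylenedioxy)-14,15-dinorlabda-6,8-dien-7-yl triflate, via potassium dienolate 6 (not isolated)
Conditions: KN(SiMe3)2, THF, −78 °C; then PhNTf2, −78 °C → 0 °C
Reagents that add atoms: N-phenylbis(trifluoromethanesulfonimide), O=S(=O)(N(c1ccccc1)S(=O)(=O)C(F)(F)F)C(F)(F)F
Why: Kinetic deprotonation of the enone at the α' carbon C6 gives the cross-conjugated dienolate, which is O-sulfonylated (enol triflate formation) and so fixes the second double bond at C6=C7.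

Step 6
Reactants: 7 13,13-(ethylenedioxy)-14,15-dinorlabda-6,8-dien-7-yl triflate
Product: 8 13,13-(ethylenedioxy)-14,15-dinorlabda-6,8-diene
Conditions: Pd(OAc)2 (cat.), PPh3, HCO2H, n-Bu3N, DMF, 60 °C
Reagents that add atoms: none
Why: Palladium-catalysed formate reduction of an alkenyl triflate (oxidative addition, decarboxylation of formate to a palladium hydride, reductive elimination) replaces the triflate by hydrogen with the double bonds in place and delivers the homoannular C6=C7–C8=C9 diene of ring B.

Step 7
Reactants: 8 13,13-(ethylenedioxy)-14,15-dinorlabda-6,8-diene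
Product: 10 13,13-(ethylenedioxy)-9α-hydroxy-14,15-dinorlabd-7-en-6-one, via 6α,9α-endoperoxide 9 (not isolated)
Conditions: O2, tetraphenylporphyrin (cat.), visible light, CH2Cl2, −20 °C; then Et3N (cat.), 0 °C → rt
Reagents that add atoms: oxygen, O=O
Why: Singlet oxygen should add to the cisoid ring B diene in a [4+2] cycloaddition from the α-face, anti to the axial C10 methyl group (as in the formation of ergosterol peroxide), which sets C9–O as α, and the Kornblum–DeLaMare rearrangement then removes the only hydrogen on a peroxide-bearing carbon (C6–H) to give the C6 ketone and the free 9α-hydroxyl.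

Step 8
Reactants: 10 13,13-(ethylenedioxy)-9α-hydroxy-14,15-dinorlabd-7-en-6-one
Product: 13 13,13-(ethylenedioxy)-9α-hydroxy-8βH-14,15-dinorlabdan-6-one, via lithium alkoxide 11 (not isolated), via dilithium enolate 12 (not isolated)
Conditions: LiN(SiMe3)2 (1 equiv), THF, −78 °C; then Li, NH3(l)/THF, −78 °C; isoprene, then solid NH4Cl
Reagents that add atoms: none
Why: Dissolving-metal (Birch-type) reduction of the enone: the β-carbon C8 should be protonated axially, from the β-face, through the chair-like enolate (the outcome known for steroidal 7-en-6-ones), so the C17 methyl ends equatorial and α, while the hydroxyl is held as its lithium alkoxide, which cannot leave from the adjacent C8 carbanion.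

Step 9
Reactants: 13 13,13-(ethylenedioxy)-9α-hydroxy-8βH-14,15-dinorlabdan-6-one
Product: 14 13,13-(ethylenedioxy)-8βH-14,15-dinorlabdane-6β,9α-diol
Conditions: NaBH4, MeOH/THF, 0 °C → rt
Reagents that add atoms: none
Why: Borohydride reduction of the hindered C6 ketone: the axial (β) trajectory is blocked by the syn-axial C10 and 4β methyl groups, so hydride should enter from the α-face and give the axial 6β-alcohol.

Step 10
Reactants: 14 13,13-(ethylenedioxy)-8βH-14,15-dinorlabdane-6β,9α-diol
Product: 15 6β-acetoxy-13,13-(ethylenedioxy)-8βH-14,15-dinorlabdan-9α-ol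
Conditions: Ac2O, DMAP (cat.), pyridine, 50 °C
Reagents that add atoms: acetic anhydride, CC(=O)OC(C)=O
Why: DMAP-catalysed acylation acetylates the secondary 6β-hydroxyl, whereas the tertiary 9α-hydroxyl next to quaternary C10 should not react under these conditions.

Step 11
Reactants: 15 6β-acetoxy-13,13-(ethylenedioxy)-8βH-14,15-dinorlabdan-9α-ol
Product: 16 6β-acetoxy-9α-hydroxy-8βH-14,15-dinorlabdan-13-one
Conditions: PPTS, acetone/H2O, 50 °C
Reagents that add atoms: water, O
Why: Mild acid-catalysed ketal hydrolysis frees the C13 methyl ketone without cleaving the acetate or dehydrating the tertiary alcohol.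

Step 12
Reactants: 16 6β-acetoxy-9α-hydroxy-8βH-14,15-dinorlabdan-13-one
Product: 17 allyl (13E)-6β-acetoxy-9α-hydroxy-8βH-labd-13-en-15-oate
Conditions: allyl diethylphosphonoacetate (slight excess over NaH), NaH, THF, 0 °C; then 16, 50 °C; minor 13Z isomer removed by chromatography
Reagents that add atoms: allyl diethylphosphonoacetate, C=CCOC(=O)CP(=O)(OCC)OCC
Why: Horner–Wadsworth–Emmons olefination of the methyl ketone with the pre-formed phosphonate anion (no free base, so the tertiary hydroxyl stays protonated and cannot add to the new enoate) should give mainly the 13E enoate, with C16 cis to the ester as step 15 requires.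

Step 13
Reactants: 17 allyl (13E)-6β-acetoxy-9α-hydroxy-8βH-labd-13-en-15-oate
Product: 18 (13E)-6β-acetoxy-9α-hydroxy-8βH-labd-13-en-15-oic acid
Conditions: Pd(PPh3)4 (cat.), morpholine, THF, rt
Reagents that add atoms: none
Why: Tsuji–Trost deallylation with zerovalent palladium and morpholine as allyl acceptor frees the acid under neutral conditions that leave the C6 acetate intact.

Step 14
Reactants: 18 (13E)-6β-acetoxy-9α-hydroxy-8βH-labd-13-en-15-oic acid
Product: 20 (13E)-6β-acetoxy-9α-hydroxy-N-(pivaloyloxy)-8βH-labd-13-en-15-amide, via benzotriazolyl ester 19 (not isolated)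
Conditions: EDC·HCl, HOBt, N-methylmorpholine, PivONH2·TfOH, CH2Cl2, 0 °C → rt
Reagents that add atoms: O-pivaloylhydroxylammonium triflate, CC(C)(C)C(=O)O[NH3+].[O-]S(=O)(=O)C(F)(F)F
Why: Carbodiimide/HOBt amide coupling of the acid with O-pivaloylhydroxylamine (freed in the flask from its triflate salt) gives the N-acyloxy amide, the nitrene precursor, under weakly basic conditions that should avoid Lossen rearrangement.

Step 15
Reactants: 20 (13E)-6β-acetoxy-9α-hydroxy-N-(pivaloyloxy)-8βH-labd-13-en-15-amide
Product: 21 6β-acetoxy-9α-hydroxy-8βH-labd-13-ene 15,16-lactam (target; C15 carbonyl, N on C16)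
Conditions: whole E. coli cells expressing an engineered cytochrome P411 lactam synthase (serine-ligated P450BM3 haem-domain variant evolved on 20), M9-N buffer pH 7.4, glucose, 5 vol% EtOH, anaerobic, 22 °C
Reagents that add atoms: none
Why: Proposed new method: the reduced (divalent iron) haem cleaves the N–O bond of 20 to an enzyme-bound iron acyl nitrenoid, which abstracts a hydrogen atom from the C16 methyl group through a six-membered transition state laid out by the planar s-cis C15(=O)–C14=C13–C16 unit and then recombines with the allylic radical at C16 (radical rebound), releasing the lactam and pivalic acid. The closest known reaction type is the intramolecular C(sp3)–H amidation of O-acyl hydroxamates to β-, γ- and δ-lactams by evolved haem nitrene transferases of the cytochrome P450 family (chemocatalytic counterpart: dioxazolone lactamisation with iridium or ruthenium catalysts); what has not been shown is an enoyl nitrenoid amidating a cis-disposed allylic methyl group to give an unsaturated γ-lactam. The five-membered ring closes by formal 1,5 C–H insertion, that is N–C bond formation at a saturated carbon (5-exo-tet-like recombination with C13=C14 staying endocyclic), and no stereocentre is created, because C16 becomes a methylene group and the alkene geometry is locked into the ring. Site selectivity is secured by the substrate: in the 13E isomer only C16 is cis to the acyl group, its C–H bonds are the weakest within reach (allylic and vinylogous to the carbonyl), C12 is held on the far side of the double bond, and rebound at the other allyl terminus (C14) would give a three-membered ring. Chemoselectivity is what the protein must supply and what small nitrene-transfer catalysts would not give reliably here: the active site has to favour hydrogen abstraction over Lossen-type migration to the vinyl isocyanate and over reduction of the nitrenoid to the primary amide, with the free C9 hydroxyl and C6 acetate untouched, and a variant doing this would have to be found by directed evolution from a known γ-lactam synthase, helped by the fatty-acid-like shape of 20 (polar acyl head, lipophilic decalin tail).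

**Compound list**
1 | (−)-sclareol, (13R)-labd-14-ene-8α,13-diol | C=C[C@](C)(O)CC[C@@H]1[C@@]2(C)CCCC(C)(C)[C@@H]2CC[C@@]1(C)O | starting material
2 | 8α-hydroxy-14,15-dinorlabdan-13-one | CC(=O)CC[C@@H]1[C@@]2(C)CCCC(C)(C)[C@@H]2CC[C@@]1(C)O | intermediate
3 | 14,15-dinorlabd-8-en-13-one | CC(=O)CCC1=C(C)CC[C@H]2C(C)(C)CCC[C@]12C | intermediate
4 | 13,13-(ethylenedioxy)-14,15-dinorlabd-8-ene | CC1(CCC2=C(C)CC[C@H]3C(C)(C)CCC[C@]23C)OCCO1 | intermediate
5 | 13,13-(ethylenedioxy)-14,15-dinorlabd-8-en-7-one | CC1(CCC2=C(C)C(=O)C[C@H]3C(C)(C)CCC[C@]23C)OCCO1 | intermediate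
6 | potassium 13,13-(ethylenedioxy)-14,15-dinorlabda-6,8-dien-7-olate | [K+].CC1(CCC2=C(C)C([O-])=C[C@H]3C(C)(C)CCC[C@]23C)OCCO1 | intermediate
7 | 13,13-(ethylenedioxy)-14,15-dinorlabda-6,8-dien-7-yl trifluoromethanesulfonate | CC1(CCC2=C(C)C(OS(=O)(=O)C(F)(F)F)=C[C@H]3C(C)(C)CCC[C@]23C)OCCO1 | intermediate
8 | 13,13-(ethylenedioxy)-14,15-dinorlabda-6,8-diene | CC1(CCC2=C(C)C=C[C@H]3C(C)(C)CCC[C@]23C)OCCO1 | intermediate
9 | 6α,9α-epidioxy-13,13-(ethylenedioxy)-14,15-dinorlabd-7-ene | CC1(CC[C@@]23OO[C@@H](C=C2C)[C@H]4C(C)(C)CCC[C@]34C)OCCO1 | intermediate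
10 | 13,13-(ethylenedioxy)-9α-hydroxy-14,15-dinorlabd-7-en-6-one | CC1(CC[C@@]2(O)C(C)=CC(=O)[C@H]3C(C)(C)CCC[C@]23C)OCCO1 | intermediate
11 | lithium 9α-alkoxide of 10 | [Li+].CC1(CC[C@@]2([O-])C(C)=CC(=O)[C@H]3C(C)(C)CCC[C@]23C)OCCO1 | intermediate
12 | dilithium 13,13-(ethylenedioxy)-9α-oxido-8βH-14,15-dinorlabd-6-en-6-olate | [Li+].[Li+].CC1(CC[C@@]2([O-])[C@H](C)C=C([O-])[C@H]3C(C)(C)CCC[C@]23C)OCCO1 | intermediate
13 | 13,13-(ethylenedioxy)-9α-hydroxy-8βH-14,15-dinorlabdan-6-one | CC1(CC[C@@]2(O)[C@H](C)CC(=O)[C@H]3C(C)(C)CCC[C@]23C)OCCO1 | intermediate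
14 | 13,13-(ethylenedioxy)-8βH-14,15-dinorlabdane-6β,9α-diol | CC1(CC[C@@]2(O)[C@H](C)C[C@@H](O)[C@H]3C(C)(C)CCC[C@]23C)OCCO1 | intermediate
15 | 6β-acetoxy-13,13-(ethylenedioxy)-8βH-14,15-dinorlabdan-9α-ol | CC1(CC[C@@]2(O)[C@H](C)C[C@@H](OC(C)=O)[C@H]3C(C)(C)CCC[C@]23C)OCCO1 | intermediate
16 | 6β-acetoxy-9α-hydroxy-8βH-14,15-dinorlabdan-13-one | CC(=O)CC[C@@]1(O)[C@H](C)C[C@@H](OC(C)=O)[C@H]2C(C)(C)CCC[C@]12C | intermediate
17 | allyl (13E)-6β-acetoxy-9α-hydroxy-8βH-labd-13-en-15-oate | C=CCOC(=O)/C=C(\C)CC[C@@]1(O)[C@H](C)C[C@@H](OC(C)=O)[C@H]2C(C)(C)CCC[C@]12C | intermediate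
18 | (13E)-6β-acetoxy-9α-hydroxy-8βH-labd-13-en-15-oic acid | OC(=O)/C=C(\C)CC[C@@]1(O)[C@H](C)C[C@@H](OC(C)=O)[C@H]2C(C)(C)CCC[C@]12C | intermediate
19 | benzotriazol-1-yl ester of 18 | O=C(On1nnc2ccccc12)/C=C(\C)CC[C@@]1(O)[C@H](C)C[C@@H](OC(C)=O)[C@H]2C(C)(C)CCC[C@]12C | intermediate
20 | (13E)-6β-acetoxy-9α-hydroxy-N-(pivaloyloxy)-8βH-labd-13-en-15-amide | CC(C)(C)C(=O)ONC(=O)/C=C(\C)CC[C@@]1(O)[C@H](C)C[C@@H](OC(C)=O)[C@H]2C(C)(C)CCC[C@]12C | intermediate
21 | 6β-acetoxy-9α-hydroxy-8βH-labd-13-ene 15,16-lactam (4-substituted 1,5-dihydro-2H-pyrrol-2-one) | CC(=O)O[C@@H]1C[C@@H](C)[C@](O)(CCC2=CC(=O)NC2)[C@@]2(C)CCCC(C)(C)[C@H]12 | target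

**Totals**
Total step count: 15. Longest linear sequence: 15 steps (1 → 21, fully linear).

**Steps most likely to fail**

Step 15 (proposed new method). What may go wrong: no productive binding or turnover of the bulky diterpenoid hydroxamate in the haem pocket, reduction of the nitrenoid to the primary amide, or Lossen-type rearrangement outrunning hydrogen abstraction. Fallback by known chemistry, setting out from 16 and coming back at 21: kinetic deprotonation on the methyl side with LiN(SiMe3)2 (2 equiv, THF, −78 °C) gives the dilithium alkoxide–enolate F1, which NBS brominates at C16 to the bromomethyl ketone F2. NaN3 in DMF then gives the azido ketone F3, an SN2 step that makes the N–C16 bond. Staudinger reduction (PPh3, THF/H2O) followed by HCl gives the amino ketone hydrochloride F4. Ketenylidenetriphenylphosphorane (Ph3P=C=C=O) with Et3N in toluene at 80 °C acylates the amine to the amide ylide F5, which closes the ring by intramolecular Wittig olefination of the C13 ketone to give 21.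

Step 8. What may go wrong: vinylogous reductive loss of the C9 oxygen from the C8 carbanion, over-reduction of the C6 carbonyl, or protonation of C8 from the α-face. Fallback, setting out from 10 and coming back at 16: Et3SiOTf with 2,6-lutidine silylates the tertiary hydroxyl to the 9-O-triethylsilyl enone F6. NaBH4 with CeCl3·7H2O (Luche reduction, hydride from the α-face) gives the 6β-allylic alcohol F7. Hydroxyl-directed hydrogenation with [Ir(cod)(PCy3)(py)]PF6 and H2 in CH2Cl2 should deliver hydrogen syn to the 6β-hydroxyl, on the β-face, while the silyl ether shields the α-face, giving the 8βH alcohol F8. Ac2O with DMAP gives the acetate F9, and aqueous HCl in THF removes the silyl ether and the dioxolane together to give 16.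

Step 2. What may go wrong: incomplete equilibration to the tetrasubstituted alkene, or diversion into intramolecular enol-ether formation between the C8 oxygen and the C13 carbonyl under acid. Fallback that avoids acid-mediated alkene isomerisation, setting out from 2 and coming back at 5: SOCl2 with pyridine in CH2Cl2 at −78 °C (kinetic anti-elimination into the axial methyl group) gives the exocyclic alkene 14,15-dinorlabd-8(17)-en-13-one F10, which is ketalised as in step 3 to the dioxolane F11. SeO2 with t-BuOOH in CH2Cl2 hydroxylates the ring allylic position to the 7α-alcohol F12, Dess–Martin periodinane gives the exocyclic enone F13, and DBU moves the double bond into conjugation inside the ring to give 5.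

**Further compounds**
F1 | step 15 | dilithium salt of the C16 (methyl-side) enolate of 16 with 9α-O-lithium | [Li+].[Li+].C=C([O-])CC[C@@]1([O-])[C@H](C)C[C@@H](OC(C)=O)[C@H]2C(C)(C)CCC[C@]12C
F2 | step 15 | 6β-acetoxy-16-bromo-9α-hydroxy-8βH-14,15-dinorlabdan-13-one | BrCC(=O)CC[C@@]1(O)[C@H](C)C[C@@H](OC(C)=O)[C@H]2C(C)(C)CCC[C@]12C
F3 | step 15 | 6β-acetoxy-16-azido-9α-hydroxy-8βH-14,15-dinorlabdan-13-one | [N-]=[N+]=NCC(=O)CC[C@@]1(O)[C@H](C)C[C@@H](OC(C)=O)[C@H]2C(C)(C)CCC[C@]12C
F4 | step 15 | 6β-acetoxy-16-amino-9α-hydroxy-8βH-14,15-dinorlabdan-13-one hydrochloride | [Cl-].[NH3+]CC(=O)CC[C@@]1(O)[C@H](C)C[C@@H](OC(C)=O)[C@H]2C(C)(C)CCC[C@]12C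
F5 | step 15 | N-(13-oxo-16-yl) (triphenylphosphoranylidene)acetamide of F4 (amide ylide) | O=C(C=P(c1ccccc1)(c1ccccc1)c1ccccc1)NCC(=O)CC[C@@]1(O)[C@H](C)C[C@@H](OC(C)=O)[C@H]2C(C)(C)CCC[C@]12C
F6 | step 8 | 13,13-(ethylenedioxy)-9α-(triethylsilyloxy)-14,15-dinorlabd-7-en-6-one | CC1(CC[C@@]2(O[Si](CC)(CC)CC)C(C)=CC(=O)[C@H]3C(C)(C)CCC[C@]23C)OCCO1
F7 | step 8 | 13,13-(ethylenedioxy)-9α-(triethylsilyloxy)-14,15-dinorlabd-7-en-6β-ol | CC1(CC[C@@]2(O[Si](CC)(CC)CC)C(C)=C[C@@H](O)[C@H]3C(C)(C)CCC[C@]23C)OCCO1
F8 | step 8 | 13,13-(ethylenedioxy)-9α-(triethylsilyloxy)-8βH-14,15-dinorlabdan-6β-ol | CC1(CC[C@@]2(O[Si](CC)(CC)CC)[C@H](C)C[C@@H](O)[C@H]3C(C)(C)CCC[C@]23C)OCCO1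
F9 | step 8 | 6β-acetoxy-13,13-(ethylenedioxy)-9α-(triethylsilyloxy)-8βH-14,15-dinorlabdane | CC1(CC[C@@]2(O[Si](CC)(CC)CC)[C@H](C)C[C@@H](OC(C)=O)[C@H]3C(C)(C)CCC[C@]23C)OCCO1
F10 | step 2 | 14,15-dinorlabd-8(17)-en-13-one | CC(=O)CC[C@H]1C(=C)CC[C@H]2C(C)(C)CCC[C@]12C
F11 | step 2 | 13,13-(ethylenedioxy)-14,15-dinorlabd-8(17)-ene | CC1(CC[C@H]2C(=C)CC[C@H]3C(C)(C)CCC[C@]23C)OCCO1
F12 | step 2 | 13,13-(ethylenedioxy)-14,15-dinorlabd-8(17)-en-7α-ol | CC1(CC[C@H]2C(=C)[C@H](O)C[C@H]3C(C)(C)CCC[C@]23C)OCCO1
F13 | step 2 | 13,13-(ethylenedioxy)-14,15-dinorlabd-8(17)-en-7-one | CC1(CC[C@H]2C(=C)C(=O)C[C@H]3C(C)(C)CCC[C@]23C)OCCO1
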